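**Plan**

- Cuts: the single bonds C10'–C11' and C10–C11. They bound the constitutionally symmetric C12 pentaene C11'=C12'–C13'(Me)=C14'–C15'=C15–C14=C13(Me)–C12=C11, which lies between two unlike ends: ring A (3-hydroxy-ε ring with the C7'–C10' diene) and ring B (3-hydroxy-β ring with the C7≡C8/C9=C10 enyne).
- Fragments: an ε-end C14 dienyl iodide, a tin/boron C12 pentaene linchpin, and an acetylenic C14 enynyl iodide. Inside the fragments the cuts are C9'–CH3 and C9–CH3 (alkyne methylalumination–iodination), C6–C7 (diynyl addition to the ring B ketone) and the two end C=C bonds of the linchpin (olefination of the C10 dialdehyde).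
- Forward: no ring is formed; rings A and B come from α-ionone and ketoisophorone. The chain is joined in one flask, first C10'–C11' (tin end), then C10–C11 (boron end); both silyl ethers are then removed.
- Stereochemistry, ring B: an ene-reductase sets the methyl-bearing centre of levodione, which directs ketone hydrogenation to the C3 carbinol and is erased when C5=C6 forms.
- Stereochemistry, ring A: C3'/C6' come from racemic α-ionone by cis-selective enone reduction and Mitsunobu inversion with (1S)-camphanic acid, which also resolves the racemate.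
- Alkene geometry: syn carbometalation, E-selective chromium olefinations, the all-E dialdehyde and stereoretentive couplings.

Key step: step 18

Remark: carotenoid numbering is used (unprimed for the acetylenic β half, primed for the ε half); commercial α-ionone is taken to be the racemate, so the ring A centres are set and resolved within the route. All polyene operations are run under argon with exclusion of light.

**Route**

Step 1
Reactants: 1 (±)-α-ionone
Product: 3 (±)-6-[(E)-but-1-en-3-yn-1-yl]-1,5,5-trimethylcyclohex-1-ene, via enol diethyl phosphate 2 (not isolated)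
Conditions: LiN(i-Pr)2 (1.1 equiv), THF, −78 °C; ClP(O)(OEt)2, −78 °C → rt; then LiN(i-Pr)2 (2.3 equiv), THF, −78 °C → rt; H2O
Reagents that add atoms: none
Why: Kinetic deprotonation of the methyl group gives the cross-conjugated enolate, O-phosphorylation gives 2, and base-induced elimination of diethyl phosphate from 2 delivers the terminal alkyne (the one-pot methyl ketone to alkyne conversion established for ionone-type dienones); C6 is still racemic here, so any epimerisation is without consequence.

Step 2
Reactants: 3 racemic ε dienyne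
Product: 4 (±)-4-[(E)-but-1-en-3-yn-1-yl]-3,5,5-trimethylcyclohex-2-en-1-one
Conditions: t-BuOOH (70% aq., 5 equiv), Rh2(cap)4 (dirhodium tetracaprolactamate, 1 mol%), ClCH2CH2Cl, 40 °C
Reagents that add atoms: tert-butyl hydroperoxide, CC(C)(C)OO
Why: Radical-chain allylic oxidation (tert-butylperoxyl radical generated by the dirhodium caprolactamate catalyst) should take the secondary allylic C3 methylene, because the only other ring allylic hydrogen, C6–H, is tertiary and flanked by the gem-dimethyl carbon and the C5 methyl, while the enyne carries no propargylic hydrogen.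

Step 3
Reactants: 4 racemic enynone
Product: 5 (±)-cis-4-[(E)-but-1-en-3-yn-1-yl]-3,5,5-trimethylcyclohex-2-en-1-ol
Conditions: NaBH4, CeCl3·7H2O, MeOH, −40 °C; chromatography to remove any trans isomer
Reagents that add atoms: none
Why: Luche 1,2-reduction; hydride should add axially to the half-chair enone on the face opposite the pseudoaxial C6 side chain, which places the new C3 hydroxyl cis to the chain (relative configuration only, the material being racemic).

Step 4
Reactants: 5 racemic cis alcohol; 6 (1S)-(−)-camphanic acid
Product: 7 (1R,4R)-4-[(E)-but-1-en-3-yn-1-yl]-3,5,5-trimethylcyclohex-2-en-1-yl (1S)-camphanate (trans; carotenoid 3'R,6'R)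
Conditions: 6 (1.5 equiv), PPh3, DIAD, toluene, 0 °C → rt; chromatography, then crystallisation of the diastereomers
Reagents that add atoms: none
Why: Mitsunobu esterification proceeds by SN2 attack of the camphanate on the C3 alkoxyphosphonium ion with inversion (the SN2' terminus C5 is fully substituted), so both enantiomers of the cis alcohol become trans esters that are diastereomers through the (1S)-camphanoyl group and can be separated, the (3'R,6'R) ester to be identified by X-ray analysis against the known camphanoyl centres.

Step 5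
Reactants: 7 (3'R,6'R)-camphanate
Product: 8 (1R,4R)-4-[(E)-but-1-en-3-yn-1-yl]-3,5,5-trimethylcyclohex-2-en-1-ol
Conditions: K2CO3, MeOH, rt
Reagents that add atoms: none
Why: Base-catalysed transesterification cleaves the ester at the acyl–oxygen bond, so the C3' configuration set in step 4 is retained and the enyne is untouched.

Step 6
Reactants: 8 (3'R,6'R)-dienynol
Product: 9 tert-butyl({(1R,4R)-4-[(E)-but-1-en-3-yn-1-yl]-3,5,5-trimethylcyclohex-2-en-1-yl}oxy)dimethylsilane
Conditions: TBSCl, imidazole, DMF, rt
Reagents that add atoms: tert-butyldimethylsilyl chloride, CC(C)(C)[Si](C)(C)Cl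
Why: Imidazole-promoted silylation of a secondary alcohol; the silyl ether masks the allylic hydroxyl against AlMe3 and the palladium steps.

Step 7
Reactants: 9 silyl-protected ε dienyne
Product: 11 ε-end C14 dienyl iodide with iodine on C10' and 7'E and 9'E geometry, via alkenyldimethylalane 10 (not isolated)
Conditions: AlMe3 (2.5 equiv), Cp2ZrCl2 (0.25 equiv), CH2Cl2, 0 °C → rt; then I2, THF, −30 → 0 °C
Reagents that add atoms: trimethylaluminium, C[Al](C)C; iodine, II
Why: Zirconium-catalysed methylalumination (Negishi carboalumination) adds methyl and aluminium syn across the terminal alkyne with aluminium on the terminal carbon, and iodinolysis of the C–Al bond of 10 with retention gives the (E)-2-methylalkenyl iodide, which fixes the C9'=C10' geometry without touching the C7'=C8' alkene or the stereocentres.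

Step 8
Reactants: 12 ketoisophorone
Product: 13 (6R)-2,2,6-trimethylcyclohexane-1,4-dione ((R)-levodione)
Conditions: ene-reductase OYE2, NADP+ (cat.), glucose dehydrogenase, D-glucose, phosphate buffer pH 6.5, 30 °C
Reagents that add atoms: none
Why: Flavin-dependent ene-reductases reduce the activated C=C of ketoisophorone by trans addition of hydride and a proton, which should set the methyl-bearing centre as R; near-neutral pH and short contact limit enolisation of the product.

Step 9
Reactants: 13 (R)-levodione
Product: 14 (4R,6R)-4-hydroxy-2,2,6-trimethylcyclohexan-1-one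
Conditions: H2 (1 atm), Raney Ni, MeOH, rt; recrystallisation
Reagents that add atoms: none
Why: The C4 carbonyl is the accessible one (C1 is flanked by a quaternary and a tertiary carbon), and hydrogen should be delivered from the equatorial side, away from the axial C2 methyl, giving the axial C4 hydroxyl trans to the equatorial C6 methyl, that is the (4R,6R) alcohol whose carbinol centre becomes C3 of the target.

Step 10
Reactants: 14 (4R,6R)-hydroxy ketone
Product: 15 (4R,6R)-4-(tert-butyldimethylsilyloxy)-2,2,6-trimethylcyclohexan-1-one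
Conditions: TBSCl, imidazole, DMF, rt
Reagents that add atoms: tert-butyldimethylsilyl chloride, CC(C)(C)[Si](C)(C)Cl
Why: Imidazole-promoted silylation of the secondary alcohol protects it against the organolithium and dehydration steps.

Step 11
Reactants: 15 silyloxy ketone; 16 1,4-bis(trimethylsilyl)buta-1,3-diyne
Product: 18 4-(tert-butyldimethylsilyloxy)-2,2,6-trimethyl-1-[4-(trimethylsilyl)buta-1,3-diyn-1-yl]cyclohexan-1-ol (4R; mixture of C1 epimers), via lithium trimethylsilylbutadiynide 17 (not isolated)
Conditions: 16 (1.3 equiv), MeLi·LiBr (1.25 equiv), THF, rt; then 15, −78 → 0 °C; aq. NH4Cl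
Reagents that add atoms: none
Why: MeLi·LiBr removes one trimethylsilyl group of 16 to give the slim and weakly basic butadiynyllithium 17, which adds 1,2 to the hindered ketone (alkynyllithium addition); the configurations at the new carbinol carbon and at the neighbouring methine do not matter because both carbons become sp2 in step 12.

Step 12
Reactants: 18 tertiary diynyl carbinol
Product: 19 tert-butyldimethyl({(1R)-3,5,5-trimethyl-4-[4-(trimethylsilyl)buta-1,3-diyn-1-yl]cyclohex-3-en-1-yl}oxy)silane
Conditions: POCl3, pyridine, 60 °C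
Reagents that add atoms: none
Why: Dehydration of the tertiary propargylic alcohol through its dichlorophosphate can only proceed toward the methine carbon, the sole neighbouring carbon that bears hydrogen, and so gives the tetrasubstituted ring alkene (C5=C6 in carotenoid numbering) conjugated with the diyne; the remote silyl ether and the C3 centre are not involved.

Step 13
Reactants: 19 silyl-capped ring B enediyne
Product: 20 {[(1R)-4-(buta-1,3-diyn-1-yl)-3,5,5-trimethylcyclohex-3-en-1-yl]oxy}(tert-butyl)dimethylsilane
Conditions: K2CO3, MeOH/THF, 0 °C → rt; used at once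
Reagents that add atoms: none
Why: Methoxide cleaves the alkynyl C–Si bond selectively (protodesilylation), while the O-silyl ether of the secondary alcohol is stable to K2CO3 in methanol.

Step 14
Reactants: 20 terminal ring B diyne
Product: 22 acetylenic C14 (E)-enynyl iodide with iodine on C10, via alkenyldimethylalane 21 (not isolated)
Conditions: AlMe3 (3 equiv), Cp2ZrCl2 (0.3 equiv), ClCH2CH2Cl, rt; then I2, THF, −30 → 0 °C
Reagents that add atoms: trimethylaluminium, C[Al](C)C; iodine, II
Why: Zirconium-catalysed methylalumination occurs at the terminal alkyne of the conjugated diyne (the ring-bound internal alkyne is shielded by the trimethylcyclohexenyl group), syn addition placing methyl on C9 and aluminium on C10, and iodinolysis of 21 with retention gives the (E)-enynyl iodide.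

Step 15
Reactants: 23 dibromomethane
Product: 24 tributyl(dibromomethyl)stannane
Conditions: LiN(i-Pr)2, Bu3SnCl, THF/Et2O, −95 °C → rt
Reagents that add atoms: tributyltin chloride, CCCC[Sn](Cl)(CCCC)CCCC
Why: Deprotonation of dibromomethane at −95 °C and immediate stannylation of the resulting lithium carbenoid by chloride displacement at tin gives the gem-dibromide needed for the chromium olefination.

Step 16
Reactants: 25 (2E,4E,6E)-2,7-dimethylocta-2,4,6-trienedial
Product: 26 (2E,4E,6E,8E)-2,7-dimethyl-9-(4,4,5,5-tetramethyl-1,3,2-dioxaborolan-2-yl)nona-2,4,6,8-tetraenal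
Conditions: 25 (3 equiv), Cl2CHBpin (1 equiv), CrCl2 (6 equiv), LiI (3 equiv), THF, rt, dark; excess 25 recovered
Reagents that add atoms: 2-(dichloromethyl)-4,4,5,5-tetramethyl-1,3,2-dioxaborolane, ClC(Cl)B1OC(C)(C)C(C)(C)O1
Why: Takai-type boryl olefination: divalent chromium converts the dihalomethylboronate (iodide-exchanged in the flask by LiI) into a geminal dichromium reagent that adds to one formyl group and eliminates to the E-alkenylboronate, monofunctionalisation being ensured statistically by the excess of the symmetric dialdehyde, which is recovered.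

Step 17
Reactants: 26 boronate aldehyde; 24 tributyl(dibromomethyl)stannane
Product: 27 tributyl[(1E,3E,5E,7E,9E)-3,8-dimethyl-10-(4,4,5,5-tetramethyl-1,3,2-dioxaborolan-2-yl)deca-1,3,5,7,9-pentaen-1-yl]stannane (C12 linchpin; tin on C11', boron on C11)
Conditions: 24 (2 equiv), CrCl2 (8 equiv), LiI (4 equiv), THF/DMF, rt, dark; chromatography on Et3N-deactivated silica
Reagents that add atoms: none
Why: The same chromium-mediated olefination with the stannyl gem-dihalide converts the remaining aldehyde into the E-alkenylstannane, the pinacolboronate and the polyene being inert to the aldehyde-specific geminal dichromium reagent.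

Step 18
Reactants: 11 ε-end C14 dienyl iodide; 27 tin/boron C12 pentaene linchpin; 22 acetylenic C14 enynyl iodide
Product: 29 bis(tert-butyldimethylsilyl) ether of the target, via polyenyl pinacolboronate 28 (not isolated)
Conditions: 11 (1.0 equiv), 27 (1.05 equiv), Pd2(dba)3 (5 mol%), AsPh3 (40 mol%), degassed DMF/THF, rt, dark; then 22 (1.1 equiv), 3 M aq. K3PO4, rt → 40 °C
Reagents that add atoms: none
Why: Oxidative addition of dienyl iodide 11 to zerovalent palladium gives an alkenyl divalent-palladium iodide that, under base-free conditions with AsPh3, transmetalates only with the C11' tributylstannyl terminus of 27 and reductively eliminates to forge C10'–C11' (Stille coupling), the pinacolboronate being unable to transmetalate without an oxygen base. Aqueous K3PO4 and enynyl iodide 22 then switch on the boron terminus of 28, and a second oxidative addition, transmetalation and reductive elimination forge C10–C11 (Suzuki–Miyaura coupling). The closest known reaction type is the one-pot Stille/Suzuki coupling of hetero-bis-metalated (tin/boron) 1,3-dienes with two different alkenyl halides, of which this pentaene is the vinylogous case. No ring is closed and no stereocentre is created; each cycle retains alkene geometry, so all eight chain E double bonds and the C7≡C8 triple bond arrive unchanged from the three fragments. The selectivity needed is site selectivity between the two termini of a constitutionally symmetric pentaene, and the substrate secures it through its unlike metals (neutral tin transmetalation versus base-gated boron transmetalation) together with the presence of only one electrophile in each stage.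

Step 19
Reactants: 29 bis-silyl ether
Product: 30 (3R,3'R,6'R)-7,8-didehydro-β,ε-carotene-3,3'-diol (all-E), the target
Conditions: TBAF, AcOH (1:1), THF, rt, dark; crystallisation
Reagents that add atoms: none
Why: Fluoride cleaves both Si–O bonds under near-neutral buffering and frees the two secondary alcohols without touching the stereocentres, the bis-allylic C6'–H or the polyene geometry; no equilibration is applied because the kinetically installed E geometry at C9=C10 next to the alkyne could drift.

**Compound list**

1 | (±)-α-ionone, (E)-4-(2,6,6-trimethylcyclohex-2-en-1-yl)but-3-en-2-one (racemate) | CC1=CCCC(C)(C)C1/C=C/C(C)=O | starting material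
2 | diethyl (E)-4-(2,6,6-trimethylcyclohex-2-en-1-yl)buta-1,3-dien-2-yl phosphate (racemate) | CC1=CCCC(C)(C)C1/C=C/C(=C)OP(=O)(OCC)OCC | intermediate
3 | (±)-6-[(E)-but-1-en-3-yn-1-yl]-1,5,5-trimethylcyclohex-1-ene (racemate) | CC1=CCCC(C)(C)C1/C=C/C#C | intermediate
4 | (±)-4-[(E)-but-1-en-3-yn-1-yl]-3,5,5-trimethylcyclohex-2-en-1-one (racemate) | CC1=CC(=O)CC(C)(C)C1/C=C/C#C | intermediate
5 | (±)-cis-4-[(E)-but-1-en-3-yn-1-yl]-3,5,5-trimethylcyclohex-2-en-1-ol (racemate; (1S,4R) enantiomer drawn) | CC1=C[C@@H](O)CC(C)(C)[C@H]1/C=C/C#C | intermediate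
6 | (1S)-(−)-camphanic acid, (1S,4R)-4,7,7-trimethyl-3-oxo-2-oxabicyclo[2.2.1]heptane-1-carboxylic acid | OC(=O)[C@@]12CC[C@@](C)(C(=O)O1)C2(C)C | starting material
7 | (1R,4R)-4-[(E)-but-1-en-3-yn-1-yl]-3,5,5-trimethylcyclohex-2-en-1-yl (1S)-camphanate (trans) | CC1=C[C@H](OC(=O)[C@@]23CC[C@@](C)(C(=O)O2)C3(C)C)CC(C)(C)[C@H]1/C=C/C#C | intermediate
8 | (1R,4R)-4-[(E)-but-1-en-3-yn-1-yl]-3,5,5-trimethylcyclohex-2-en-1-ol (trans) | CC1=C[C@H](O)CC(C)(C)[C@H]1/C=C/C#C | intermediate
9 | tert-butyl({(1R,4R)-4-[(E)-but-1-en-3-yn-1-yl]-3,5,5-trimethylcyclohex-2-en-1-yl}oxy)dimethylsilane | CC1=C[C@H](O[Si](C)(C)C(C)(C)C)CC(C)(C)[C@H]1/C=C/C#C | intermediate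
10 | (1E,3E)-dienyl(dimethyl)alane from 9 (aluminium on C10', methyl on C9') | CC1=C[C@H](O[Si](C)(C)C(C)(C)C)CC(C)(C)[C@H]1/C=C/C(C)=C/[Al](C)C | intermediate
11 | tert-butyl({(1R,4R)-4-[(1E,3E)-4-iodo-3-methylbuta-1,3-dien-1-yl]-3,5,5-trimethylcyclohex-2-en-1-yl}oxy)dimethylsilane (ε-end C14 dienyl iodide) | CC1=C[C@H](O[Si](C)(C)C(C)(C)C)CC(C)(C)[C@H]1/C=C/C(C)=C/I | intermediate
12 | ketoisophorone, 2,6,6-trimethylcyclohex-2-ene-1,4-dione | CC1=CC(=O)CC(C)(C)C1=O | starting material
13 | (6R)-2,2,6-trimethylcyclohexane-1,4-dione ((R)-levodione) | C[C@@H]1CC(=O)CC(C)(C)C1=O | intermediate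
14 | (4R,6R)-4-hydroxy-2,2,6-trimethylcyclohexan-1-one | C[C@@H]1C[C@@H](O)CC(C)(C)C1=O | intermediate
15 | (4R,6R)-4-(tert-butyldimethylsilyloxy)-2,2,6-trimethylcyclohexan-1-one | C[C@@H]1C[C@@H](O[Si](C)(C)C(C)(C)C)CC(C)(C)C1=O | intermediate
16 | 1,4-bis(trimethylsilyl)buta-1,3-diyne | C[Si](C)(C)C#CC#C[Si](C)(C)C | starting material
17 | lithium 4-(trimethylsilyl)buta-1,3-diyn-1-ide | [Li]C#CC#C[Si](C)(C)C | intermediate
18 | 4-(tert-butyldimethylsilyloxy)-2,2,6-trimethyl-1-[4-(trimethylsilyl)buta-1,3-diyn-1-yl]cyclohexan-1-ol (4R,6R; C1 epimers) | C[C@@H]1C[C@@H](O[Si](C)(C)C(C)(C)C)CC(C)(C)C1(O)C#CC#C[Si](C)(C)C | intermediate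
19 | tert-butyldimethyl({(1R)-3,5,5-trimethyl-4-[4-(trimethylsilyl)buta-1,3-diyn-1-yl]cyclohex-3-en-1-yl}oxy)silane | C[Si](C)(C)C#CC#CC1=C(C)C[C@@H](O[Si](C)(C)C(C)(C)C)CC1(C)C | intermediate
20 | {[(1R)-4-(buta-1,3-diyn-1-yl)-3,5,5-trimethylcyclohex-3-en-1-yl]oxy}(tert-butyl)dimethylsilane | C#CC#CC1=C(C)C[C@@H](O[Si](C)(C)C(C)(C)C)CC1(C)C | intermediate
21 | (E)-enynyl(dimethyl)alane from 20 (aluminium on C10, methyl on C9) | C[Al](C)/C=C(\C)C#CC1=C(C)C[C@@H](O[Si](C)(C)C(C)(C)C)CC1(C)C | intermediate
22 | tert-butyl({(1R)-4-[(E)-4-iodo-3-methylbut-3-en-1-yn-1-yl]-3,5,5-trimethylcyclohex-3-en-1-yl}oxy)dimethylsilane (acetylenic C14 enynyl iodide) | I/C=C(\C)C#CC1=C(C)C[C@@H](O[Si](C)(C)C(C)(C)C)CC1(C)C | intermediate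
23 | dibromomethane | BrCBr | starting material
24 | tributyl(dibromomethyl)stannane | CCCC[Sn](CCCC)(CCCC)C(Br)Br | intermediate
25 | (2E,4E,6E)-2,7-dimethylocta-2,4,6-trienedial | O=C/C(C)=C/C=C/C=C(C)/C=O | starting material
26 | (2E,4E,6E,8E)-2,7-dimethyl-9-(4,4,5,5-tetramethyl-1,3,2-dioxaborolan-2-yl)nona-2,4,6,8-tetraenal | O=C/C(C)=C/C=C/C=C(C)/C=C/B1OC(C)(C)C(C)(C)O1 | intermediate
27 | tributyl[(1E,3E,5E,7E,9E)-3,8-dimethyl-10-(4,4,5,5-tetramethyl-1,3,2-dioxaborolan-2-yl)deca-1,3,5,7,9-pentaen-1-yl]stannane (C12 linchpin) | CCCC[Sn](CCCC)(CCCC)/C=C/C(C)=C/C=C/C=C(C)/C=C/B1OC(C)(C)C(C)(C)O1 | intermediate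
28 | all-E ε-half polyenyl pinacolboronate (ring A silyl ether, chain C7' to C11, boron on C11) | CC1=C[C@H](O[Si](C)(C)C(C)(C)C)CC(C)(C)[C@H]1/C=C/C(C)=C/C=C/C(C)=C/C=C/C=C(C)/C=C/B1OC(C)(C)C(C)(C)O1 | intermediate
29 | (3R,3'R,6'R)-3,3'-bis(tert-butyldimethylsilyloxy)-7,8-didehydro-β,ε-carotene (all-E) | CC1=C[C@H](O[Si](C)(C)C(C)(C)C)CC(C)(C)[C@H]1/C=C/C(C)=C/C=C/C(C)=C/C=C/C=C(C)/C=C/C=C(\C)C#CC1=C(C)C[C@@H](O[Si](C)(C)C(C)(C)C)CC1(C)C | intermediate
30 | (3R,3'R,6'R)-7,8-didehydro-β,ε-carotene-3,3'-diol (all-E) | CC1=C[C@H](O)CC(C)(C)[C@H]1/C=C/C(C)=C/C=C/C(C)=C/C=C/C=C(C)/C=C/C=C(\C)C#CC1=C(C)C[C@@H](O)CC1(C)C | target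

**Totals and risks**

Total step count: 19.
Longest linear sequence: 9 steps (steps 1–7, 18, 19 from α-ionone; the ring B branch, steps 8–14, 18, 19, is equally long).

Steps most likely to fail:

1. Step 18. During the one-pot sequence the boronate terminus may transmetalate prematurely, or the bis-metalated pentaene may suffer protodestannylation and E/Z drift, so that the two halves are attached unselectively or incompletely. The fallback makes the same two bonds in separate operations, so that tin and boron never share a molecule. It sets out from boronate aldehyde 26. Suzuki–Miyaura coupling of 26 with enynyl iodide 22 (Pd(PPh3)4, aq. K3PO4, THF) should give the silyl-protected acetylenic apo-aldehyde F1. Chromium-mediated stannyl olefination of F1 with 24 (CrCl2, LiI, THF/DMF) should give the polyenylstannane F2. Base-free Stille coupling of F2 with dienyl iodide 11 (Pd2(dba)3, AsPh3, DMF) comes back to the route at 29.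

2. Step 2. Hydrogen abstraction at the bis-allylic C6–H, or peroxyl attack on the enyne, may compete with oxidation at C3 and give regioisomeric or over-oxidised material. The fallback oxidises before the alkyne exists, with the side-chain ketone masked, and sets out from 1. Ketalisation (ethylene glycol, PPTS, benzene, reflux with water removal) gives α-ionone ethylene ketal F3. Allylic oxidation (t-BuOOH, Rh2(cap)4) gives the 3-oxo ketal F4, and Luche reduction gives the cis-hydroxy ketal F5. Silylation (TBSCl, imidazole) gives the silyl ether ketal F6, and mild deketalisation (PPTS, wet acetone) gives cis-3-silyloxy-α-ionone F7. The protocol of step 1 then passes through the enol phosphate F8 to the silyl dienyne F9. TBAF comes back to the route at 5; steps 2 and 3 are bypassed.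

3. Step 3. Hydride delivery to the C3 carbonyl may show poor or reversed facial selectivity and leave the trans alcohol as a major component, which the inversion step cannot use. The fallback sets out from 4. The racemic trans alcohol F10 is separated from the cis isomer by chromatography, or made the major product with a bulky hydride such as LiBH(s-Bu)3. It is acylated with retention by (1S)-camphanoyl chloride (pyridine, DMAP, CH2Cl2). Separation of the two trans camphanates comes back to the route at 7, so cis and trans material converge on the same ester.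

Further compounds
F1 | step 18 | (2E,4E,6E,8E,10E)-polyenal: ring B silyl ether, C7≡C8, chain C9 to C12' ending in the formyl carbon C12' | O=C/C(C)=C/C=C/C=C(C)/C=C/C=C(\C)C#CC1=C(C)C[C@@H](O[Si](C)(C)C(C)(C)C)CC1(C)C
F2 | step 18 | all-E polyenylstannane from F1 (tributylstannyl on C11') | CCCC[Sn](CCCC)(CCCC)/C=C/C(C)=C/C=C/C=C(C)/C=C/C=C(\C)C#CC1=C(C)C[C@@H](O[Si](C)(C)C(C)(C)C)CC1(C)C
F3 | step 2 | α-ionone ethylene ketal (racemate) | CC1=CCCC(C)(C)C1/C=C/C2(C)OCCO2
F4 | step 2 | 3-oxo-α-ionone ethylene ketal (racemate) | CC1=CC(=O)CC(C)(C)C1/C=C/C2(C)OCCO2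
F5 | step 2 | cis-3-hydroxy-α-ionone ethylene ketal (racemate; one enantiomer drawn) | CC1=C[C@@H](O)CC(C)(C)[C@H]1/C=C/C2(C)OCCO2
F6 | step 2 | cis-3-(tert-butyldimethylsilyloxy)-α-ionone ethylene ketal (racemate; one enantiomer drawn) | CC1=C[C@@H](O[Si](C)(C)C(C)(C)C)CC(C)(C)[C@H]1/C=C/C2(C)OCCO2
F7 | step 2 | cis-3-(tert-butyldimethylsilyloxy)-α-ionone (racemate; one enantiomer drawn) | CC1=C[C@@H](O[Si](C)(C)C(C)(C)C)CC(C)(C)[C@H]1/C=C/C(C)=O
F8 | step 2 | enol diethyl phosphate of F7 (racemate; one enantiomer drawn) | CC1=C[C@@H](O[Si](C)(C)C(C)(C)C)CC(C)(C)[C@H]1/C=C/C(=C)OP(=O)(OCC)OCC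
F9 | step 2 | silyl ether of cis dienynol 5 (racemate; one enantiomer drawn) | CC1=C[C@@H](O[Si](C)(C)C(C)(C)C)CC(C)(C)[C@H]1/C=C/C#C
F10 | step 3 | (±)-trans-4-[(E)-but-1-en-3-yn-1-yl]-3,5,5-trimethylcyclohex-2-en-1-ol (racemate of 8; (1R,4R) enantiomer drawn) | CC1=C[C@H](O)CC(C)(C)[C@H]1/C=C/C#C
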